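**Retrosynthetic overview**
1. Feature: the target is a biflavone joined C6(u1)–C8(u2). u1 is the 5,7-dihydroxy-4'-methoxyflavone half, with ring O1 para to the axis. u2 is the 5,4'-dihydroxy-7-methoxyflavone half, with ring O1 ortho to the axis. Each phloroglucinol ring A offers two oxygens that could close ring C, and each half needs its own ring B, so oxygen and aryl group must be assigned half by half.
2. Last disconnection: the four benzyl ethers come off, and both pyranone rings C are opened at O1–C2, which leads back to bis(1,3-diketone) 18.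
3. Key disconnection: u1-C2–C3 and u2-C2–C3 are cut together. This leads to bis(ester) 17, with 4-methoxybenzoyl on u1-O1, 4-benzyloxybenzoyl on u2-O1, and both O5 blocked as benzyl ethers.
4. The esters are removed (open u1-O1 acylated first, axis-flanked u2-O1 second). The axis is cut by Suzuki-Miyaura coupling of boronate 6 with iodide 10, both made from 2,4,6-trihydroxyacetophenone.
5. Ring order: rings A and B are bought. The two rings C form together in step 15, after the key step has built their carbon chains.

Key step: step 14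

Assumption: the SMILES gives no descriptor for the hindered C6(u1)–C8(u2) axis, so the axis is made as the racemate; the molecule has no stereocentre. Flavone numbering (u1-O1, u2-O5 and so on) is also used for the future positions in all precursors.

**Step 1**
Reactants: 1 2,4,6-trihydroxyacetophenone
Product: 2 1-[4-(benzyloxy)-2,6-dihydroxyphenyl]ethanone
Conditions: BnBr (1.0 equiv), K2CO3 (1.0 equiv), DMF, rt
Reagents that add atoms: benzyl bromide, BrCc1ccccc1
Why: Williamson ether synthesis: the 4-OH is the most acidic hydroxyl and the only one not hydrogen-bonded to the acetyl C=O, so one equivalent of halide should react there first (future u1-O7), and over-benzylated material is removable by chromatography.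

**Step 2**
Reactants: 2 1-[4-(benzyloxy)-2,6-dihydroxyphenyl]ethanone
Product: 3 1-[4-(benzyloxy)-2-hydroxy-6-(methoxymethoxy)phenyl]ethanone
Conditions: MOMCl (1.1 equiv), iPr2NEt (1.5 equiv), CH2Cl2, 0 °C to rt
Reagents that add atoms: chloromethyl methyl ether, COCCl
Why: O-alkylation of a phenol to a MOM acetal: the two phenols of 2 are equivalent, and once one is capped the other is held in a strong chelate that an amine base does not open, so the reaction should stop at the mono-ether that marks the future u1-O1.

**Step 3**
Reactants: 3 1-[4-(benzyloxy)-2-hydroxy-6-(methoxymethoxy)phenyl]ethanone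
Product: 4 1-[4-(benzyloxy)-2-hydroxy-3-iodo-6-(methoxymethoxy)phenyl]ethanone
Conditions: NIS (1.0 equiv), DMF, 0 °C to rt, dark
Reagents that add atoms: N-iodosuccinimide, O=C1CCC(=O)N1I
Why: Electrophilic aromatic iodination under neutral conditions: in 2-hydroxy-4,6-dialkoxyacetophenones the halogen enters C3 next to the free chelated phenol rather than the more crowded C5 between two ethers, and the absence of acid keeps the MOM group.

**Step 4**
Reactants: 4 1-[4-(benzyloxy)-2-hydroxy-3-iodo-6-(methoxymethoxy)phenyl]ethanone
Product: 5 1-[2,4-bis(benzyloxy)-3-iodo-6-(methoxymethoxy)phenyl]ethanone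
Conditions: BnBr (1.5 equiv), K2CO3 (2 equiv), DMF, 60 °C
Reagents that add atoms: benzyl bromide, BrCc1ccccc1
Why: Williamson ether synthesis under forcing conditions that open the chelate: the phenol that directed the iodine becomes the u1-O5 benzyl ether, so iodine now lies between two benzyl ethers with the MOM-masked u1-O1 para to it, a pattern that direct iodination could not give.

**Step 5**
Reactants: 5 1-[2,4-bis(benzyloxy)-3-iodo-6-(methoxymethoxy)phenyl]ethanone
Product: 6 1-[2,4-bis(benzyloxy)-6-(methoxymethoxy)-3-(4,4,5,5-tetramethyl-1,3,2-dioxaborolan-2-yl)phenyl]ethanone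
Conditions: HBpin (2 equiv), Et3N (3 equiv), PdCl2(MeCN)2 (3 mol %), SPhos (12 mol %), 1,4-dioxane, 80 °C
Reagents that add atoms: pinacolborane, CC1(C)OBOC1(C)C
Why: Palladium-catalysed Miyaura-type borylation of an aryl iodide with pinacolborane: the bulky biarylphosphine copes with di-ortho-alkoxy iodides, the hindered ketone and the acetal and benzyl ethers are tolerated, and the amine base does not support C–H arylation of the neighbouring benzyl rings.

**Step 6**
Reactants: 1 2,4,6-trihydroxyacetophenone
Product: 7 1-(2,6-dihydroxy-4-methoxyphenyl)ethanone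
Conditions: Me2SO4 (1.0 equiv), K2CO3 (1.0 equiv), acetone, reflux
Reagents that add atoms: dimethyl sulfate, COS(=O)(=O)OC
Why: Williamson-type O-methylation: as in step 1 the non-chelated, most acidic 4-OH reacts first and becomes the 7-methoxy group of u2.

**Step 7**
Reactants: 7 1-(2,6-dihydroxy-4-methoxyphenyl)ethanone
Product: 8 1-[2-(benzyloxy)-6-hydroxy-4-methoxyphenyl]ethanone
Conditions: BnBr (1.05 equiv), K2CO3 (1.2 equiv), acetone, reflux
Reagents that add atoms: benzyl bromide, BrCc1ccccc1
Why: Williamson ether synthesis on one of two equivalent phenols: the remaining phenol is chelated and inert under these mild conditions, so mono-benzylation (future u2-O5) is expected.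

**Step 8**
Reactants: 8 1-[2-(benzyloxy)-6-hydroxy-4-methoxyphenyl]ethanone
Product: 9 1-[6-(benzyloxy)-2-hydroxy-3-iodo-4-methoxyphenyl]ethanone
Conditions: NIS (1.0 equiv), DMF, 0 °C to rt, dark
Reagents that add atoms: N-iodosuccinimide, O=C1CCC(=O)N1I
Why: Electrophilic aromatic iodination with the same preference as in step 3: iodine enters between the free phenol and the methoxy group, and here that phenol is kept as the future u2-O1, which places O1 ortho to the axis.

**Step 9**
Reactants: 9 1-[6-(benzyloxy)-2-hydroxy-3-iodo-4-methoxyphenyl]ethanone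
Product: 10 1-[6-(benzyloxy)-3-iodo-4-methoxy-2-(methoxymethoxy)phenyl]ethanone
Conditions: NaH (1.1 equiv), MOMCl (1.3 equiv), THF–DMF, 0 °C
Reagents that add atoms: chloromethyl methyl ether, COCCl
Why: O-alkylation of a sodium phenoxide to a MOM acetal: the phenol is far more acidic than the methyl ketone, so a slight excess of hydride forms only the phenoxide, which is reactive enough to be capped despite its two ortho neighbours.

**Step 10**
Reactants: 6 1-[2,4-bis(benzyloxy)-6-(methoxymethoxy)-3-(4,4,5,5-tetramethyl-1,3,2-dioxaborolan-2-yl)phenyl]ethanone (1.5 equiv); 10 1-[6-(benzyloxy)-3-iodo-4-methoxy-2-(methoxymethoxy)phenyl]ethanone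
Product: 11 3,3'-diacetyl-2,4',6-tris(benzyloxy)-6'-methoxy-2',4-bis(methoxymethoxy)biphenyl (unprimed ring = u1; primed ring = u2)
Conditions: Pd(OAc)2 (5 mol %), SPhos (10 mol %), K3PO4 (3 equiv), toluene–H2O 10:1, 100 °C, degassed
Reagents that add atoms: none
Why: Suzuki-Miyaura coupling with a bulky electron-rich biarylphosphine, the catalyst type used for tetra-ortho-substituted biaryls: zerovalent palladium inserts into the carbon–iodine bond of 10, whose neighbours are OMe and OMOM, so no benzyl ring sits next to palladium for a competing C–H arylation, and the new axis forms as the racemate.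

**Step 11**
Reactants: 11 3,3'-diacetyl-2,4',6-tris(benzyloxy)-6'-methoxy-2',4-bis(methoxymethoxy)biphenyl
Product: 12 3,3'-diacetyl-2,4',6-tris(benzyloxy)-2',4-dihydroxy-6'-methoxybiphenyl (u1-O1-H and u2-O1-H free)
Conditions: conc. HCl (cat.), MeOH–THF 2:1, 50 °C
Reagents that add atoms: none
Why: Acid-catalysed acetal exchange with methanol: MOM ethers ortho to an aryl ketone cleave readily, while benzyl and methyl ethers and the hindered ketones are untouched by dilute acid.

**Step 12**
Reactants: 12 3,3'-diacetyl-2,4',6-tris(benzyloxy)-2',4-dihydroxy-6'-methoxybiphenyl; 13 4-methoxybenzoyl chloride (1.0 equiv)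
Product: 14 mono-ester of 12 carrying the 4-methoxybenzoate on u1-O1 (biphenyl O4), u2-O1-H still free
Conditions: pyridine–CH2Cl2, 0 °C to rt, slow addition of 13, no DMAP
Reagents that add atoms: none
Why: O-acylation of a phenol with an acid chloride in pyridine under kinetic control: u1-O1-H has only the acetyl group and a ring hydrogen beside it, whereas u2-O1-H is wedged between its acetyl group and the perpendicular 2,6-bis(benzyloxy)aryl ring, so one equivalent should be taken up by u1-O1.

**Step 13**
Reactants: 14 mono-ester carrying the 4-methoxybenzoate on u1-O1; 15 4-(benzyloxy)benzoic acid (2 equiv)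
Product: 17 biaryl bis(acetophenone) bis(aroyl ester) (4-methoxybenzoate on u1-O1; 4-benzyloxybenzoate on u2-O1), via 4-(benzyloxy)benzoyl chloride 16 (not isolated)
Conditions: 15, (COCl)2, DMF (cat.), CH2Cl2, rt, evaporate; then 14, Et3N (3 equiv), DMAP (0.1 equiv), CH2Cl2, rt to 40 °C
Reagents that add atoms: oxalyl chloride, O=C(Cl)C(Cl)=O (supplies the chlorine of 16 only)
Why: Acid chloride formation followed by DMAP-catalysed acylation: only one phenol is left, so excess reagent and nucleophilic catalysis can overcome its crowding, while the low DMAP loading and mild temperature leave the electron-rich anisoate on u1-O1 in place and are too weakly basic to start an acyl shift.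

**Step 14**
Reactants: 17 biaryl bis(acetophenone) bis(aroyl ester)
Product: 18 biaryl bis(1,3-diketone) with u1-O1-H and u2-O1-H free
Conditions: KOtBu (6 equiv), THF (0.02 M), 0 °C to rt; then 1 M HCl
Reagents that add atoms: none
Why: KOtBu deprotonates both acetyl CH3 groups, and each enolate carbon adds to the carbonyl of the aroyl ester on the neighbouring ring oxygen through a six-membered tetrahedral intermediate that collapses with loss of the phenoxide, which forms u1-C2–C3 and u2-C2–C3 and frees u1-O1 and u2-O1. This is the Baker-Venkataraman rearrangement (an intramolecular Claisen-type O-to-C acyl transfer), well established for 2-aroyloxy-4,6-dialkoxyacetophenones including 3-substituted ones, and here it runs at two sites of one molecule. Each diketone is deprotonated as soon as it forms, which makes both shifts irreversible and explains why at least four equivalents of base are needed. No ring is closed and no stereocentre is created; the racemic axis is only carried along. The selectivity required is that each aroyl group stays in its own half: the six-membered intramolecular transfer should far outrun a bimolecular transfer at high dilution, and the only conceivable cross-axis attack (u1 enolate on the u2 ester) would need a nine-membered transition state across a twisted biaryl. Because u1-O5 and u2-O5 are benzyl ethers, the phenoxide released beside each diketone is the only oxygen able to close that pyranone, so ring B identity and the closing oxygen are fixed for both halves in this one operation.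

**Step 15**
Reactants: 18 biaryl bis(1,3-diketone)
Product: 19 5,7-bis(benzyloxy)-6-{5-(benzyloxy)-2-[4-(benzyloxy)phenyl]-7-methoxy-4-oxo-4H-chromen-8-yl}-2-(4-methoxyphenyl)-4H-chromen-4-one
Conditions: conc. H2SO4 (cat., about 1 vol %), AcOH, 60 °C
Reagents that add atoms: none
Why: Acid-catalysed cyclodehydration of o-hydroxyaryl 1,3-diketones, the closing stage of the Baker-Venkataraman flavone synthesis: each free phenol adds 6-exo-trig to its aroyl C=O and water is lost, and the catalytic acid and moderate temperature keep the O5 benzyl ethers on until both rings C are closed, which excludes closure on O5 and a Wessely-Moser type 6/8 isomerisation.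

**Step 16**
Reactants: 19 tetra-O-benzyl biflavone
Product: 20 5,7-dihydroxy-6-[5-hydroxy-2-(4-hydroxyphenyl)-7-methoxy-4-oxo-4H-chromen-8-yl]-2-(4-methoxyphenyl)-4H-chromen-4-one (target)
Conditions: H2 (1 atm), Pd/C (10 wt %), THF–MeOH 1:1, rt
Reagents that add atoms: none
Why: Catalytic hydrogenolysis of aryl benzyl ethers: at atmospheric pressure and room temperature the four O–benzyl bonds are cleaved well before the conjugated C2=C3 bonds of the flavones are reduced, and the two methyl ethers are inert.

**Compound list**
1 | 2,4,6-trihydroxyacetophenone | CC(=O)c1c(O)cc(O)cc1O | starting material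
2 | 1-[4-(benzyloxy)-2,6-dihydroxyphenyl]ethanone | CC(=O)c1c(O)cc(OCc2ccccc2)cc1O | intermediate
3 | 1-[4-(benzyloxy)-2-hydroxy-6-(methoxymethoxy)phenyl]ethanone | CC(=O)c1c(O)cc(OCc2ccccc2)cc1OCOC | intermediate
4 | 1-[4-(benzyloxy)-2-hydroxy-3-iodo-6-(methoxymethoxy)phenyl]ethanone | CC(=O)c1c(O)c(I)c(OCc2ccccc2)cc1OCOC | intermediate
5 | 1-[2,4-bis(benzyloxy)-3-iodo-6-(methoxymethoxy)phenyl]ethanone | CC(=O)c1c(OCc2ccccc2)c(I)c(OCc2ccccc2)cc1OCOC | intermediate
6 | 1-[2,4-bis(benzyloxy)-6-(methoxymethoxy)-3-(4,4,5,5-tetramethyl-1,3,2-dioxaborolan-2-yl)phenyl]ethanone | CC(=O)c1c(OCOC)cc(OCc2ccccc2)c(B2OC(C)(C)C(C)(C)O2)c1OCc1ccccc1 | intermediate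
7 | 1-(2,6-dihydroxy-4-methoxyphenyl)ethanone | CC(=O)c1c(O)cc(OC)cc1O | intermediate
8 | 1-[2-(benzyloxy)-6-hydroxy-4-methoxyphenyl]ethanone | CC(=O)c1c(O)cc(OC)cc1OCc1ccccc1 | intermediate
9 | 1-[6-(benzyloxy)-2-hydroxy-3-iodo-4-methoxyphenyl]ethanone | CC(=O)c1c(O)c(I)c(OC)cc1OCc1ccccc1 | intermediate
10 | 1-[6-(benzyloxy)-3-iodo-4-methoxy-2-(methoxymethoxy)phenyl]ethanone | CC(=O)c1c(OCOC)c(I)c(OC)cc1OCc1ccccc1 | intermediate
11 | 3,3'-diacetyl-2,4',6-tris(benzyloxy)-6'-methoxy-2',4-bis(methoxymethoxy)biphenyl (racemic axis) | CC(=O)c1c(OCOC)cc(OCc2ccccc2)c(-c2c(OC)cc(OCc3ccccc3)c(C(C)=O)c2OCOC)c1OCc1ccccc1 | intermediate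
12 | 3,3'-diacetyl-2,4',6-tris(benzyloxy)-2',4-dihydroxy-6'-methoxybiphenyl | CC(=O)c1c(O)cc(OCc2ccccc2)c(-c2c(OC)cc(OCc3ccccc3)c(C(C)=O)c2O)c1OCc1ccccc1 | intermediate
13 | 4-methoxybenzoyl chloride | COc1ccc(cc1)C(Cl)=O | starting material
14 | mono-ester of 12, 4-methoxybenzoate on u1-O1 | CC(=O)c1c(OC(=O)c2ccc(OC)cc2)cc(OCc2ccccc2)c(-c2c(OC)cc(OCc3ccccc3)c(C(C)=O)c2O)c1OCc1ccccc1 | intermediate
15 | 4-(benzyloxy)benzoic acid | O=C(O)c1ccc(OCc2ccccc2)cc1 | starting material
16 | 4-(benzyloxy)benzoyl chloride (not isolated) | O=C(Cl)c1ccc(OCc2ccccc2)cc1 | intermediate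
17 | biaryl bis(acetophenone) bis(aroyl ester), 4-methoxybenzoate on u1-O1 and 4-benzyloxybenzoate on u2-O1 | CC(=O)c1c(OC(=O)c2ccc(OC)cc2)cc(OCc2ccccc2)c(-c2c(OC)cc(OCc3ccccc3)c(C(C)=O)c2OC(=O)c2ccc(OCc3ccccc3)cc2)c1OCc1ccccc1 | intermediate
18 | biaryl bis(1,3-diketone), u1-O1-H and u2-O1-H free | COc1ccc(cc1)C(=O)CC(=O)c1c(O)cc(OCc2ccccc2)c(-c2c(OC)cc(OCc3ccccc3)c(C(=O)CC(=O)c3ccc(OCc4ccccc4)cc3)c2O)c1OCc1ccccc1 | intermediate
19 | 5,7-bis(benzyloxy)-6-{5-(benzyloxy)-2-[4-(benzyloxy)phenyl]-7-methoxy-4-oxo-4H-chromen-8-yl}-2-(4-methoxyphenyl)-4H-chromen-4-one | COc1ccc(-c2cc(=O)c3c(OCc4ccccc4)c(-c4c(OC)cc(OCc5ccccc5)c5c(=O)cc(-c6ccc(OCc7ccccc7)cc6)oc45)c(OCc4ccccc4)cc3o2)cc1 | intermediate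
20 | 5,7-dihydroxy-6-[5-hydroxy-2-(4-hydroxyphenyl)-7-methoxy-4-oxo-4H-chromen-8-yl]-2-(4-methoxyphenyl)-4H-chromen-4-one (CNP0290866.0) | COc1ccc(-c2cc(=O)c3c(O)c(-c4c(OC)cc(O)c5c(=O)cc(-c6ccc(O)cc6)oc45)c(O)cc3o2)cc1 | target

**Total step count:** 16.
**Longest linear sequence:** 12 steps (steps 1–5, then 10–16).

**Steps most likely to fail**

Step 14.
- What may go wrong: one of the two acyl shifts, most likely the one at the crowded u2 site, may lag behind. Meanwhile tert-butoxide would slowly strip aroyl groups from ester that has not yet rearranged, and the result would be partly rearranged and de-aroylated material.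
- Fallback: build the two halves one after the other, so that each shift is driven and purified alone. It sets out from 14. Treatment with KOtBu (5 equiv) in THF should give the u1 diketone–u2 acetophenone biaryl F1. Catalytic H2SO4 in AcOH closes ring C of u1 to the u1 flavone–u2 acetophenone F2. Its single phenol (u2-O1) is esterified with acid chloride 16 (Et3N, DMAP, CH2Cl2) to the u1 flavone–u2 aroyl ester F3. A second, now single, Baker-Venkataraman shift with KOtBu gives the u1 flavone–u2 diketone F4. Acid cyclodehydration brings the sequence back to the route at 19.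

Step 10.
- What may go wrong: transmetalation at a boron atom flanked by two benzyloxy groups may be slow, and protodeboronation of the electron-rich boronate by the aqueous base may then overtake the coupling.
- Fallback: a Negishi coupling free of base and water. It sets out from 5. Insertion of Zn dust in the presence of LiCl (THF, 40 °C) tolerates the ketone and should give [3-acetyl-2,6-bis(benzyloxy)-4-(methoxymethoxy)phenyl]zinc iodide F5. This is coupled with iodide 10 using Pd2(dba)3 and RuPhos in THF at 70 °C, a catalyst system suited to tetra-ortho-substituted biaryls. The sequence comes back to the route at 11.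

Step 12.
- What may go wrong: discrimination between the two chelated phenols may be insufficient, or over-acylation may occur. Either would place the anisoyl group in the wrong half and destroy the site encoding.
- Fallback: remove the choice by never having both phenols free at once. It sets out from the unprotected iodophenol 9. Coupling with boronate 6 under the conditions of step 10, with one more equivalent of K3PO4, should give the biaryl with u1-O1 as MOM ether and u2-O1 free F6. Its only phenol is esterified with 16 (Et3N, DMAP) to the u2 ester–u1 MOM ether F7. TFA in CH2Cl2 at 0 °C followed by aqueous work-up removes the acetal without touching the ester and gives the u2 ester with u1-O1 free F8. Acylation with 13 in pyridine comes back to the route at 17.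

**Further compounds**
F1 | step 14 | u1 diketone–u2 acetophenone biaryl (both O1 phenols free) | COc1ccc(cc1)C(=O)CC(=O)c1c(O)cc(OCc2ccccc2)c(-c2c(OC)cc(OCc3ccccc3)c(C(C)=O)c2O)c1OCc1ccccc1
F2 | step 14 | u1 flavone–u2 acetophenone, 6-[3-acetyl-4-(benzyloxy)-2-hydroxy-6-methoxyphenyl]-5,7-bis(benzyloxy)-2-(4-methoxyphenyl)-4H-chromen-4-one | COc1ccc(-c2cc(=O)c3c(OCc4ccccc4)c(-c4c(OC)cc(OCc5ccccc5)c(C(C)=O)c4O)c(OCc4ccccc4)cc3o2)cc1
F3 | step 14 | u1 flavone–u2 aroyl ester, 4-(benzyloxy)benzoate of F2 | COc1ccc(-c2cc(=O)c3c(OCc4ccccc4)c(-c4c(OC)cc(OCc5ccccc5)c(C(C)=O)c4OC(=O)c4ccc(OCc5ccccc5)cc4)c(OCc4ccccc4)cc3o2)cc1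
F4 | step 14 | u1 flavone–u2 diketone | COc1ccc(-c2cc(=O)c3c(OCc4ccccc4)c(-c4c(OC)cc(OCc5ccccc5)c(C(=O)CC(=O)c5ccc(OCc6ccccc6)cc5)c4O)c(OCc4ccccc4)cc3o2)cc1
F5 | step 10 | [3-acetyl-2,6-bis(benzyloxy)-4-(methoxymethoxy)phenyl]zinc iodide | CC(=O)c1c(OCOC)cc(OCc2ccccc2)c([Zn]I)c1OCc1ccccc1
F6 | step 12 | biaryl with u1-O1 as MOM ether and u2-O1 free | CC(=O)c1c(OCOC)cc(OCc2ccccc2)c(-c2c(OC)cc(OCc3ccccc3)c(C(C)=O)c2O)c1OCc1ccccc1
F7 | step 12 | u2 ester–u1 MOM ether, 4-(benzyloxy)benzoate of F6 | CC(=O)c1c(OCOC)cc(OCc2ccccc2)c(-c2c(OC)cc(OCc3ccccc3)c(C(C)=O)c2OC(=O)c2ccc(OCc3ccccc3)cc2)c1OCc1ccccc1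
F8 | step 12 | u2 ester with u1-O1 free | CC(=O)c1c(O)cc(OCc2ccccc2)c(-c2c(OC)cc(OCc3ccccc3)c(C(C)=O)c2OC(=O)c2ccc(OCc3ccccc3)cc2)c1OCc1ccccc1
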